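The plateau comes first. One flask of substrate, reagent and free catalyst is followed, and the question is how much target stands at the time of the look and which action raises it.

| flask | substrate | reagent | free catalyst | temperature | remark | time |
|---|---|---|---|---|---|---|
| east | 5.0 × 10⁻⁴ M | 0.55 mM | 50 µM | 50 °C | the very flask that is asked about, followed so far |  |
| west | 3.4 × 10⁻⁴ M | 0.55 mM | 50 µM | 56 °C | run made earlier |  |
| flask | 5.0 × 10⁻⁴ M | 0.550 mM | 50 µM | 50 °C |  | 10 min |

- blue: at 10 min take out 90% of the target then present, then wait 10 min
- teal: at 10 min add reagent, 50.0% of the amount charged, then wait 10 min
- green: at 10 min add free catalyst, 100% of the amount charged, then wait 10 min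
- violet: at 10 min raise the temperature by 25 K, then wait 10 min
- ochre: change nothing and wait 10 min more

* target, in percent of the substrate first charged, at 10 min
* what to do for the largest gain in target; "none" if nothing gains more than 2 percentage points (blue / teal / green / violet / ochre / none)
* target present, with what was taken out counted in, in percent of the substrate first charged, after violet
* target present, with what was taken out counted in, in percent of the substrate first charged, after ochre

- target that was removed still counts
- steps under discussion: reagent + free catalyst -> catalyst intermediate A; catalyst intermediate A -> catalyst intermediate B; substrate + catalyst intermediate B -> catalyst intermediate C; catalyst intermediate C -> catalyst intermediate D; catalyst intermediate D -> free catalyst + target; target <-> isomer of the product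
- additions bring no volume worth counting

east run (percent of the substrate charged)

| time / min | target / % | substrate / % |
|---|---|---|
| 1.33 | 21.8 | 37.5 |
| 2.50 | 27.7 | 6.2 |
| 4.00 | 26.7 | 0.1 |
| 5.00 | 25.7 | 0 |
| 6.00 | 27.0 | 0.1 |

Read down the east table. In its first row substrate stands at 37.5% and target at 21.8%, and in the second 6.2% and 27.7%, so target climbs while substrate is consumed. In the last rows substrate reads 0.1% or less, and target reads 26.7%, 25.7%, 27.0%, which differ by about the scatter of 1 percentage point. The catalyst charge equals 10.0% of the substrate charge, so forms of the catalyst hold at most that much of the substrate, and what they and target do not hold must stand as isomer of the product. The mean of those rows, 26.5%, is the plateau share, the part of the reacted substrate that stands as target once the readings stop moving.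

west run (percent of the substrate charged)

| time / min | target / % | substrate / % |
|---|---|---|
| 0.417 | 20.0 | 51.5 |
| 0.833 | 30.7 | 20.9 |
| 1.33 | 37.0 | 3.4 |
| 2.50 | 38.9 | 1.0 |
| 5.00 | 37.6 | 0.3 |

The west table, at 56 °C, levels at 38.2%, higher than the east share. The west run differs from the east run in substrate as well as in temperature, but a first-order step each way has a ratio free of concentration, so this rise is read as the work of temperature.

Each substrate turned over costs one reagent, so the reckoning made here, at one temperature and once the readings stop moving, is target = plateau share × the smaller of one and the equivalents of reagent to substrate. In this reckoning the crossing at one equivalent is where control passes from the reagent to the share. The flask has 1.10 equivalents, which gives 26.5%. With substrate reading 0.1% in the east run, added reagent or catalyst finds little to turn over. Blue, if the remainder splits again at the same share, gains 18 points in this reckoning. Between the two plateaus, as read, the share gained 12 points from 50 °C to 56 °C, and violet offers 25 K, so violet is the choice made here.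

The forecast gives 26.5%, 26.5% after ochre and 74% after violet, and chooses violet: “That points to a fast target ⇌ isomer equilibrium, not slow loss.”

The flask gives 26.3%, 26.3% after ochre and 72.1% after violet. The best action is violet, gaining 46 points against 17 points for blue.

    reagent + free catalyst → catalyst intermediate A (k = 1600 M⁻¹ s⁻¹, Ea = 43.0 kJ mol⁻¹)
    catalyst intermediate A → catalyst intermediate B (k = 0.930 s⁻¹, Ea = 77.0 kJ mol⁻¹)
    substrate + catalyst intermediate B → catalyst intermediate C (k = 1300 M⁻¹ s⁻¹, Ea = 41.0 kJ mol⁻¹)
    catalyst intermediate C → catalyst intermediate D (k = 32.0 s⁻¹, Ea = 71.0 kJ mol⁻¹)
    catalyst intermediate D → free catalyst + target (k = 0.130 s⁻¹, Ea = 89.0 kJ mol⁻¹)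
    target ⇌ isomer of the product (K = 2.80, k = 0.0710 s⁻¹, Ea = 93.0 kJ mol⁻¹, ΔH = −74.0 kJ mol⁻¹)
    (constants at 50 °C)

Target and isomer of the product relax with a half-life of 0.120 min, both directions together, by that step taken by itself, which is far shorter than the 10 min of the look. The flask holds target 26.3% and isomer 73.7% at that time and target 26.3% at 100 min, which is thermodynamic control. With 8.5 × 10⁻⁴ M of substrate the equivalents fall to 0.647 equiv, reagent becomes the limiting reagent, and the plateau share gives 17.1%. That flask gives 17.0%, with 35% of its substrate left and reagent at 0%.

The data are calculated with constants of no real substance; the scatter is artificial.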